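**Plan**
- Retrosynthesis: the exocyclic C7=CH2 is traced back to a C7–CH2OH allylic alcohol (reductive 1,3-transposition), the C3–CH3 bond is cut (methyl addition to a C3 ketone), then C10–Br (enolate bromination of a C9 ketone), then the C6–C7 bond of ring A. This last cut opens the spirocycle to a phenol carrying an ynone chain, which is cut at the acyl–alkyne bond and the aryl–CMe2 bond.
- Enabling feature: ring B carries oxygen on C3 and chlorine on C2, with C3 para to the spiro carbon C6. Ring B is therefore a reduced 4-alkyl-2-chlorophenol whose para carbon can attack a tethered alkyne.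
- Forward order: the chain is assembled on 2-chloroanisole (Friedel–Crafts alkylation, Weinreb amide, acetylide). Ring A then closes onto the arene, which becomes ring B as a 2-chlorodienone. Ring B is reduced in two stages, ring A is brominated and reduced, the ring B ketone is released and methylated, and the exocyclic alkene is made last.
- Stereochemistry: C6 comes from the chiral catalyst of the ring closure. C10 is set by equilibration while C2 is still sp2 (conformational relay across the spiro centre). C9 follows from hydride addition trans to bromine, C2 from equilibration to equatorial chlorine, and C3 from equatorial methyl addition.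

Key step: step 5

Remark on numbering: all spirocycles are numbered as spiro[5.5]undecanes with C1–C5 in ring B (Cl on C2, oxygen on C3), C6 as the spiro carbon and C7–C11 in ring A (one-carbon branch on C7, oxygen on C9, Br on C10, gem-dimethyl on C11). CIP descriptors change along the route only where substituent priorities change; the spatial arrangement at C6 is the same from the key step to the target.

Assumption: the (R)-phosphate is taken as the antipode that gives the (6R)-spirocycle in the key step; if the sense of induction is the opposite, the (S)-phosphate is used and nothing else changes.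

**Route**

Step 1
Reactants: 1 2-chloroanisole; 2 3-methylbut-2-enoic acid
Product: 3 3-(3-chloro-4-methoxyphenyl)-3-methylbutanoic acid
Conditions: AlCl3 (2.5 equiv), CH2Cl2, 0 °C to rt; aq HCl
Reagents that add atoms: none
Why: Friedel–Crafts alkylation: AlCl3 turns the unsaturated acid into a tertiary cation equivalent that attacks the position para to the methoxy group, the most activated and least hindered site of the chloroanisole.

Step 2
Reactants: 3 3-(3-chloro-4-methoxyphenyl)-3-methylbutanoic acid
Product: 4 3-(3-chloro-4-hydroxyphenyl)-3-methylbutanoic acid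
Conditions: BBr3 (3 equiv), CH2Cl2, −78 to 0 °C; H2O
Reagents that add atoms: none
Why: Lewis-acid cleavage of the aryl methyl ether (BBr3 demethylation), done before any ynone exists so that no nucleophilic or strongly acidic deprotection ever has to be run on the sensitive chain.

Step 3
Reactants: 4 3-(3-chloro-4-hydroxyphenyl)-3-methylbutanoic acid
Product: 5 3-(3-chloro-4-hydroxyphenyl)-N-methoxy-N,3-dimethylbutanamide
Conditions: MeNH(OMe)·HCl, EDC·HCl, HOBt (cat.), iPr2NEt, CH2Cl2, 0 °C to rt
Reagents that add atoms: N,O-dimethylhydroxylamine hydrochloride, CNOC.Cl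
Why: Carbodiimide-mediated amidation to the Weinreb amide; the activated ester is aminolysed by the hydroxylamine much faster than it is attacked by the weakly nucleophilic chlorophenol.

Step 4
Reactants: 5 3-(3-chloro-4-hydroxyphenyl)-N-methoxy-N,3-dimethylbutanamide; 6 tert-butyldimethyl(prop-2-yn-1-yloxy)silane
Product: 8 1-{[tert-butyl(dimethyl)silyl]oxy}-6-(3-chloro-4-hydroxyphenyl)-6-methylhept-2-yn-4-one, via lithium acetylide 7 (not isolated)
Conditions: 6 (3 equiv), n-BuLi (2.9 equiv), THF, −78 °C; then 5, −78 to 0 °C; aq NH4Cl
Reagents that add atoms: none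
Why: Weinreb ketone synthesis: the first equivalent of acetylide only deprotonates the phenol, the second adds to the amide, and the chelated tetrahedral lithium adduct survives until work-up, so neither over-addition nor conjugate addition to the ynone can take place.

Step 5
Reactants: 8 1-{[tert-butyl(dimethyl)silyl]oxy}-6-(3-chloro-4-hydroxyphenyl)-6-methylhept-2-yn-4-one
Product: 9 (6R)-7-({[tert-butyl(dimethyl)silyl]oxy}methyl)-2-chloro-11,11-dimethylspiro[5.5]undeca-1,4,7-triene-3,9-dione
Conditions: Ph3PAuCl (5 mol %), silver (R)-3,3′-bis(2,4,6-triisopropylphenyl)-1,1′-binaphthyl-2,2′-diyl phosphate (5 mol %), toluene, 0 °C to rt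
Reagents that add atoms: none
Why: Proposed new method: the cationic monovalent gold fragment binds the alkyne, which the ynone carbonyl polarises so that the arene carbon para to OH (the ipso carbon) attacks the distal alkyne carbon anti to gold; protodeauration with transfer of the phenolic proton to the phosphate then gives the cross-conjugated 2-chlorodienone. The closest known reaction type is the silver-, copper- and gold-catalysed dearomatising spirocyclisation of phenol- and indole-tethered ynones, which closes five-membered rings, in racemic form for phenols and in enantioenriched form for indoles with chiral silver phosphates. Ring A closes here in the 6-endo-dig mode, one atom larger than in those cases; the gem-dimethyl group favours the folded chain (Thorpe–Ingold effect), attack at the proximal alkyne carbon is electronically mismatched for an ynone, and the ortho carbons are meta to OH and would need a seven-membered ring. The only new stereocentre is the spiro carbon C6, whose two ring B arms differ solely by the chlorine; it is to be set by the chiral phosphate counter-anion, which is hydrogen-bonded to the phenolic OH right beside that chlorine, accepts the proton in the bond-forming event and so decides which face of the arene the gold-bound alkyne reaches. The step needs ipso regioselectivity, secured by the para-hydroxyl group and the tether length, and enantioface selectivity at the ipso carbon, which rests on the catalyst alone and is the uncertain point.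

Step 6
Reactants: 9 (6R)-7-({[tert-butyl(dimethyl)silyl]oxy}methyl)-2-chloro-11,11-dimethylspiro[5.5]undeca-1,4,7-triene-3,9-dione
Product: 10 (6R)-7-({[tert-butyl(dimethyl)silyl]oxy}methyl)-2-chloro-11,11-dimethylspiro[5.5]undeca-1,7-diene-3,9-dione
Conditions: (Ph3P)3RhCl (5 mol %), H2 (1 atm), benzene, rt
Reagents that add atoms: none
Why: Homogeneous hydrogenation, which in cross-conjugated cyclohexadienones saturates only the unhindered disubstituted double bond (C4=C5) and leaves the chlorine-bearing C1=C2 bond, the trisubstituted ring A enone and the C–Cl bond untouched; no stereocentre is formed.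

Step 7
Reactants: 10 (6R)-7-({[tert-butyl(dimethyl)silyl]oxy}methyl)-2-chloro-11,11-dimethylspiro[5.5]undeca-1,7-diene-3,9-dione
Product: 11 (6R)-7-({[tert-butyl(dimethyl)silyl]oxy}methyl)-2-chloro-11,11-dimethyl-3-[(triethylsilyl)oxy]spiro[5.5]undeca-2,7-dien-9-one
Conditions: (Ph3P)3RhCl (2 mol %), Et3SiH (1.5 equiv), benzene, 50 °C
Reagents that add atoms: triethylsilane, CC[SiH](CC)CC
Why: Rhodium-catalysed 1,4-hydrosilylation of an enone with a monohydrosilane puts hydride on C1 and silicon on oxygen; the β,β-disubstituted ring A enone is too hindered to compete, and the chloro-enolate is stored as a silyl enol ether whose sp2 C2 is needed for the stereochemical relay of step 8.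

Step 8
Reactants: 11 (6R)-7-({[tert-butyl(dimethyl)silyl]oxy}methyl)-2-chloro-11,11-dimethyl-3-[(triethylsilyl)oxy]spiro[5.5]undeca-2,7-dien-9-one
Product: 14 (6S,10S)-10-bromo-7-({[tert-butyl(dimethyl)silyl]oxy}methyl)-2-chloro-11,11-dimethyl-3-[(triethylsilyl)oxy]spiro[5.5]undeca-2,7-dien-9-one, via lithium dienolate 12 (not isolated), via (10R)-bromo epimer 13 (not isolated)
Conditions: LiN(SiMe3)2 (1.1 equiv), THF, −78 °C; NBS (1.05 equiv), −78 °C; aq NH4Cl; then DBU (0.3 equiv), CH2Cl2, rt
Reagents that add atoms: N-bromosuccinimide, O=C1CCC(=O)N1Br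
Why: Kinetic α′-deprotonation of the enone (ring B, being an enol ether, has no acidic hydrogen) and enolate bromination, followed by base-mediated epimerisation, so that C10 is set under thermodynamic control: bromine should sit equatorial and cis to the ring B arm that ring A holds pseudo-equatorial, and that arm should be C1 because the C7 substituent can lean only towards the side whose neighbour C2 is sp2 and carries no syn-axial hydrogen, whereas the C4 side has one; C11 is quaternary, so DBU cannot eliminate HBr, and any remaining minor epimer is removed by chromatography.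

Step 9
Reactants: 14 (6S,10S)-10-bromo-7-({[tert-butyl(dimethyl)silyl]oxy}methyl)-2-chloro-11,11-dimethyl-3-[(triethylsilyl)oxy]spiro[5.5]undeca-2,7-dien-9-one
Product: 15 (6S,9R,10S)-10-bromo-7-({[tert-butyl(dimethyl)silyl]oxy}methyl)-2-chloro-11,11-dimethyl-3-[(triethylsilyl)oxy]spiro[5.5]undeca-2,7-dien-9-ol
Conditions: iBu2AlH (2.2 equiv), CH2Cl2, −78 °C; aq potassium sodium tartrate
Reagents that add atoms: none
Why: 1,2-Reduction of the α′-bromo enone by a bulky aluminium hydride, which approaches C9 along the equatorial trajectory, away from the axial methyl group on C11, and so should give the axial alcohol cis to the equatorial bromine (9R), the usual outcome for 2-bromocyclohexanones with hindered hydrides; the silyl enol ether and both carbon–halogen bonds are inert at −78 °C.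

Step 10
Reactants: 15 (6S,9R,10S)-10-bromo-7-({[tert-butyl(dimethyl)silyl]oxy}methyl)-2-chloro-11,11-dimethyl-3-[(triethylsilyl)oxy]spiro[5.5]undeca-2,7-dien-9-ol
Product: 17 (2S,6S,9R,10S)-10-bromo-2-chloro-9-hydroxy-7-(hydroxymethyl)-11,11-dimethylspiro[5.5]undec-7-en-3-one, via (2R)-chloro epimer 16 (not isolated)
Conditions: HF·pyridine, THF–pyridine, 0 °C to rt; aq NaHCO3; then Et3N (0.2 equiv), CH2Cl2, rt
Reagents that add atoms: none
Why: Fluoride-mediated desilylation cleaves the silyl enol ether and the silyl ether in one operation, and amine-catalysed enolisation then equilibrates C2 to the epimer with equatorial chlorine cis to C11 (2S), because ring B keeps the CMe2 carbon equatorial and an axial chlorine would clash with the axial C7 substituent.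

Step 11
Reactants: 17 (2S,6S,9R,10S)-10-bromo-2-chloro-9-hydroxy-7-(hydroxymethyl)-11,11-dimethylspiro[5.5]undec-7-en-3-one
Product: 18 (2S,3R,6S,9R,10S)-10-bromo-2-chloro-7-(hydroxymethyl)-3,11,11-trimethylspiro[5.5]undec-7-ene-3,9-diol
Conditions: MeTi(OiPr)3 (5 equiv, from MeLi and ClTi(OiPr)3), THF, −30 to 0 °C; aq NH4Cl
Reagents that add atoms: methyllithium, [Li]C, used as methyltitanium triisopropoxide, C[Ti](OC(C)C)(OC(C)C)OC(C)C
Why: 1,2-Addition of a non-basic methyltitanium reagent to the only ketone: the bulky reagent should prefer the equatorial trajectory at C3 (the axial one is shielded by the axial hydrogens on C1 and C5), so methyl ends equatorial and the tertiary hydroxyl axial and cis to chlorine (3R), the sense also found for methyl additions to 2-chlorocyclohexanones; the reagent does not enolise the α-chloro ketone, and two equivalents are consumed by the free hydroxyl groups.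

Step 12
Reactants: 18 (2S,3R,6S,9R,10S)-10-bromo-2-chloro-7-(hydroxymethyl)-3,11,11-trimethylspiro[5.5]undec-7-ene-3,9-diol
Product: 21 (2S,3R,6S,9R,10S)-10-bromo-2-chloro-3,11,11-trimethyl-7-methylidenespiro[5.5]undecane-3,9-diol, via sulfonylhydrazine adduct 19 (not isolated), via allylic diazene 20 (not isolated)
Conditions: PPh3 (1.5 equiv), DEAD (1.5 equiv), 2-nitrobenzenesulfonylhydrazide (1.5 equiv), THF, −30 °C; then rt
Reagents that add atoms: none
Why: Reductive 1,3-transposition of an allylic alcohol: the Mitsunobu reaction alkylates the sulfonylhydrazide only at the primary allylic alcohol, loss of sulfinic acid gives the allylic diazene, and its retro-ene loss of N2 places hydrogen on C8 and the double bond exocyclic at C7; no stereocentre is touched and the secondary bromide and chloride are left alone.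

**Compound list**

1 | 2-chloroanisole | COc1ccccc1Cl | starting material
2 | 3-methylbut-2-enoic acid | CC(C)=CC(=O)O | starting material
3 | 3-(3-chloro-4-methoxyphenyl)-3-methylbutanoic acid | COc1ccc(C(C)(C)CC(=O)O)cc1Cl | intermediate
4 | 3-(3-chloro-4-hydroxyphenyl)-3-methylbutanoic acid | CC(C)(CC(=O)O)c1ccc(O)c(Cl)c1 | intermediate
5 | 3-(3-chloro-4-hydroxyphenyl)-N-methoxy-N,3-dimethylbutanamide | CON(C)C(=O)CC(C)(C)c1ccc(O)c(Cl)c1 | intermediate
6 | tert-butyldimethyl(prop-2-yn-1-yloxy)silane | C#CCO[Si](C)(C)C(C)(C)C | starting material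
7 | (3-{[tert-butyl(dimethyl)silyl]oxy}prop-1-yn-1-yl)lithium (not isolated) | [Li]C#CCO[Si](C)(C)C(C)(C)C | intermediate
8 | 1-{[tert-butyl(dimethyl)silyl]oxy}-6-(3-chloro-4-hydroxyphenyl)-6-methylhept-2-yn-4-one | CC(C)(CC(=O)C#CCO[Si](C)(C)C(C)(C)C)c1ccc(O)c(Cl)c1 | intermediate
9 | (6R)-7-({[tert-butyl(dimethyl)silyl]oxy}methyl)-2-chloro-11,11-dimethylspiro[5.5]undeca-1,4,7-triene-3,9-dione | CC(C)(C)[Si](C)(C)OCC1=CC(=O)CC(C)(C)[C@]12C=CC(=O)C(Cl)=C2 | intermediate
10 | (6R)-7-({[tert-butyl(dimethyl)silyl]oxy}methyl)-2-chloro-11,11-dimethylspiro[5.5]undeca-1,7-diene-3,9-dione | CC(C)(C)[Si](C)(C)OCC1=CC(=O)CC(C)(C)[C@]12CCC(=O)C(Cl)=C2 | intermediate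
11 | (6R)-7-({[tert-butyl(dimethyl)silyl]oxy}methyl)-2-chloro-11,11-dimethyl-3-[(triethylsilyl)oxy]spiro[5.5]undeca-2,7-dien-9-one | CC(C)(C)[Si](C)(C)OCC1=CC(=O)CC(C)(C)[C@]12CCC(O[Si](CC)(CC)CC)=C(Cl)C2 | intermediate
12 | lithium C9=C10 dienolate of 11, (6R) (not isolated) | CC(C)(C)[Si](C)(C)OCC1=CC(O[Li])=CC(C)(C)[C@]12CCC(O[Si](CC)(CC)CC)=C(Cl)C2 | intermediate
13 | (6S,10R)-10-bromo-7-({[tert-butyl(dimethyl)silyl]oxy}methyl)-2-chloro-11,11-dimethyl-3-[(triethylsilyl)oxy]spiro[5.5]undeca-2,7-dien-9-one (not isolated, epimerised to 14) | CC(C)(C)[Si](C)(C)OCC1=CC(=O)[C@H](Br)C(C)(C)[C@]12CCC(O[Si](CC)(CC)CC)=C(Cl)C2 | intermediate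
14 | (6S,10S)-10-bromo-7-({[tert-butyl(dimethyl)silyl]oxy}methyl)-2-chloro-11,11-dimethyl-3-[(triethylsilyl)oxy]spiro[5.5]undeca-2,7-dien-9-one | CC(C)(C)[Si](C)(C)OCC1=CC(=O)[C@@H](Br)C(C)(C)[C@]12CCC(O[Si](CC)(CC)CC)=C(Cl)C2 | intermediate
15 | (6S,9R,10S)-10-bromo-7-({[tert-butyl(dimethyl)silyl]oxy}methyl)-2-chloro-11,11-dimethyl-3-[(triethylsilyl)oxy]spiro[5.5]undeca-2,7-dien-9-ol | CC(C)(C)[Si](C)(C)OCC1=C[C@@H](O)[C@@H](Br)C(C)(C)[C@]12CCC(O[Si](CC)(CC)CC)=C(Cl)C2 | intermediate
16 | (2R,6S,9R,10S)-10-bromo-2-chloro-9-hydroxy-7-(hydroxymethyl)-11,11-dimethylspiro[5.5]undec-7-en-3-one (not isolated, epimerised to 17) | OCC1=C[C@@H](O)[C@@H](Br)C(C)(C)[C@]12CCC(=O)[C@H](Cl)C2 | intermediate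
17 | (2S,6S,9R,10S)-10-bromo-2-chloro-9-hydroxy-7-(hydroxymethyl)-11,11-dimethylspiro[5.5]undec-7-en-3-one | OCC1=C[C@@H](O)[C@@H](Br)C(C)(C)[C@]12CCC(=O)[C@@H](Cl)C2 | intermediate
18 | (2S,3R,6S,9R,10S)-10-bromo-2-chloro-7-(hydroxymethyl)-3,11,11-trimethylspiro[5.5]undec-7-ene-3,9-diol | OCC1=C[C@@H](O)[C@@H](Br)C(C)(C)[C@]12CC[C@@](C)(O)[C@@H](Cl)C2 | intermediate
19 | N-{[(2S,3R,6S,9R,10S)-10-bromo-2-chloro-3,9-dihydroxy-3,11,11-trimethylspiro[5.5]undec-7-en-7-yl]methyl}-N-(2-nitrobenzenesulfonyl)hydrazine (not isolated) | NN(CC1=C[C@@H](O)[C@@H](Br)C(C)(C)[C@]12CC[C@@](C)(O)[C@@H](Cl)C2)S(=O)(=O)c1ccccc1[N+](=O)[O-] | intermediate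
20 | {[(2S,3R,6S,9R,10S)-10-bromo-2-chloro-3,9-dihydroxy-3,11,11-trimethylspiro[5.5]undec-7-en-7-yl]methyl}diazene (not isolated) | N=NCC1=C[C@@H](O)[C@@H](Br)C(C)(C)[C@]12CC[C@@](C)(O)[C@@H](Cl)C2 | intermediate
21 | (2S,3R,6S,9R,10S)-10-bromo-2-chloro-3,11,11-trimethyl-7-methylidenespiro[5.5]undecane-3,9-diol | C=C1C[C@@H](O)[C@@H](Br)C(C)(C)[C@]12CC[C@@](C)(O)[C@@H](Cl)C2 | target

**Step count and risks**

Total: 12 steps. Longest linear sequence: 12 steps from 2-chloroanisole (1); compounds 2 and 6 are purchased.

Steps most likely to fail:

1. Step 5. Face selection at the ipso carbon may be poor, because the only difference between the two arene faces is a chlorine far from the metal, and the phosphate-paired gold may also turn over slowly. Fallback, setting out from 8: the closure is run with achiral AgOSO2CF3 (10 mol %, CH2Cl2, rt), the catalyst class established for racemic phenol–ynone ipso-cyclisations, to give racemic 7-({[tert-butyl(dimethyl)silyl]oxy}methyl)-2-chloro-11,11-dimethylspiro[5.5]undeca-1,4,7-triene-3,9-dione F1. The enantiomers of F1 are then separated by preparative chromatography on an amylose-carbamate chiral stationary phase; the (6R)-enantiomer is compound 9, where the route is rejoined.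

2. Step 8. The equilibrium between the two C10 epimers may lie too close to unity, since the only link between ring A and the remote ring B is the conformational preference described in the step. Fallback, setting out from 11 and returning at 14: stereoselection is moved from a single equilibration to separation with recycling. After bromination and the DBU treatment, the diastereomers 14 and 13 are separated by chromatography; recovered 13 is returned to DBU and separated again, so that the material is funnelled to 14 over a few cycles. This makes no compound outside the list (entry F0).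

3. Step 7. Hydride transfer to C1, which sits next to the quaternary spiro carbon, may be slow, or rhodium hydride may reduce the C–Cl bond. Fallback, setting out from 10: conjugate reduction with stoichiometric [(Ph3P)CuH]6 in wet benzene at rt should give (6R)-7-({[tert-butyl(dimethyl)silyl]oxy}methyl)-2-chloro-11,11-dimethylspiro[5.5]undec-7-ene-3,9-dione F2 as a mixture of C2 epimers. Soft enolisation of F2 with Et3SiOSO2CF3 (1.05 equiv) and Et3N at −78 °C, directed to the more acidic chlorine-bearing carbon, then returns to compound 11.

Further compounds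
F1 | step 5 | racemic 7-({[tert-butyl(dimethyl)silyl]oxy}methyl)-2-chloro-11,11-dimethylspiro[5.5]undeca-1,4,7-triene-3,9-dione | CC(C)(C)[Si](C)(C)OCC1=CC(=O)CC(C)(C)C12C=CC(=O)C(Cl)=C2
F0 | step 8 | none | none
F2 | step 7 | (6R)-7-({[tert-butyl(dimethyl)silyl]oxy}methyl)-2-chloro-11,11-dimethylspiro[5.5]undec-7-ene-3,9-dione (both C2 epimers) | CC(C)(C)[Si](C)(C)OCC1=CC(=O)CC(C)(C)[C@]12CCC(=O)C(Cl)C2
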